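(All constants are invented; the run is a simulation.)

You sent me 4 questions and a hunch that idle complex would hold most of the catalyst. I went to the balance of the catalyst, the reagent charged in the smallest amount.

substrate 0.80 M; solid reagent 0.800 M; free catalyst 4.0 mM; added ligand 15 mM

    substrate + free catalyst → free catalyst + open intermediate (k1 = 0.022 M⁻¹ s⁻¹)
    solid reagent ⇌ partner, rate k2*(cs2 - [partner]) while solid is left; crystals form when [partner] > cs2 (cs2 = 0.67 M, k2 = 2.0 × 10⁻⁴ s⁻¹)
    partner + catalyst intermediate → free catalyst + product (k3 = 0.27 M⁻¹ s⁻¹)
    free catalyst + open intermediate ⇌ catalyst intermediate (K4 = 2.2 M⁻¹, k4 = 0.053 M⁻¹ s⁻¹)
    free catalyst + added ligand ⇌ idle complex, settled at all times (K5 = 130 M⁻¹)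

- solid reagent is a solid; its amount is given per volume of the solution
- at the start none of the solid reagent is in solution
- charge of substrate (flask): 0.80 M

- the form that holds most of the catalyst when 5.0% of the substrate are converted (catalyst intermediate / idle complex / free catalyst)
- its share of the catalyst then
- apparent order in free catalyst when 5.0% of the substrate are converted (percent change of the rate of making product for one percent more free catalyst charged)
- factor on the rate of making product when 5.0% of the substrate are converted if free catalyst is charged twice over

Free catalyst, idle complex and catalyst intermediate had to add up to the charge. Setting catalyst intermediate aside for a moment, the balance with the added ligand gave 2.48 mM of idle complex, which is 61.9% of the catalyst. That left 1.52 mM as the free level, the free catalyst remaining after the ligand has taken its part.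

Substrate opened pseudo-first-order, at the first rate constant times the free level, so I put 5.0% conversion at 0.425 h, when dissolving had brought 0.177 M of partner. With about 0.0400 M of open intermediate, catalyst intermediate came to 1.12% of the catalyst, far below idle complex. So my reckoning went with your hunch: idle complex held most, though it lies outside the working round and isn't its resting state.

I took the rate of making product as capture of open intermediate times the forward share, the part of catalyst intermediate going on to product rather than falling back, which was 66.5%. With the charge doubled, the free level rose to 3.40 mM, or 2.24 times as much. But the same conversion came at 0.190 h, with 0.0858 M of partner and a forward share of 49.0%. That made my factor 1.65, and for a small step the same sum gave an order of 0.795.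

The forecast said idle complex at 61%, with “an order a bit below one”, 0.8, and a factor of 1.66. The run gave idle complex at 61.3%, catalyst intermediate at 1.07%, order 0.79 and factor 1.63, with the conversion reached at 0.429 h. After 2.00 h the free level gave open intermediate a capture half-life of 2.39 h, and the run's reading was 2.4 h, far longer than the 0.088 min in which partner turned over catalyst intermediate. At that time open intermediate stood at 16.8% of the substrate charged and catalyst intermediate at 1.70% of the catalyst charged.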